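Its constants are invented, and the outcome is calculated.

Of what you charged, the pre-initiator is 1.92% of the free monomer, and you want a quick number for the chain length in this flask, with your hunch that the chains come out long.

free monomer 13 mM; pre-initiator 0.25 mM; time 2.0 h

    free monomer + initiator → living end + monomer in chains (k1 = 0.00248 M⁻¹ s⁻¹)
    free monomer + living end → monomer in chains + living end, rate k2*[living end]*[free monomer] (k2 = 14.5 M⁻¹ s⁻¹)
    monomer in chains → over-reaction product (k3 = 7.46 × 10⁻⁷ s⁻¹)
    free monomer + initiator → spent initiator (k4 = 0.0434 M⁻¹ s⁻¹)
    pre-initiator → initiator (k5 = 3.93 × 10⁻⁵ s⁻¹)

- whether the average number of monomer units in a chain (chains begun, living or dead) reaches 200 by 2.0 h (no / yes)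
- average number of monomer units in a chain (chains begun, living or dead) at 2.0 h

- the average divides the monomer in chains by the number of chains begun, living and dead together
- run time (flask): 2.0 h

I reckon with fractions left, and I carry one quantity. It is 5.41%, the chain share: the rate constant of the chain-starting step over the sum of that constant and the one of the step to spent initiator, which is the part of consumed initiator that begins a chain. Both steps use the same pair, so this selectivity stays put as the flask runs.

In this flask, 75.4% of the pre-initiator is left at 2.0 h. While the free monomer stays near its charge, initiator is consumed pseudo-first-order with a lifetime of 0.466 h, shorter than 2.0 h, so I take the unused stock as release rate times lifetime and reckon 19.7% of the pre-initiator charge as consumed. The chain share turns that into 1.06% of the pre-initiator charge as chains begun.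

I let living ends rise in a straight line after that lifetime, which leaves 89.9% of the free monomer. I drop the over-reaction, its half-life of 11 d being longer than 2.0 h. The monomer gone, over the chains begun, gives 494, more than 200.

The forecast says yes, at 540 (from 480 to 600), on the ground that “only about 5% of the initiator consumed starts a chain”. My figure is lower than the forecast's.

The simulation gives yes, with 556 at 2.0 h. Growth on living ends takes free monomer faster than chain starting does, with half-lives of 5.2 h against 230 d at 2.00 h. That ratio means about 1062 units join per chain begun at that moment, more than the running average. In this flask at 20.0 h, with 5.90% of the pre-initiator left and 26.8% of its charge standing as initiator, the chain share gives 3.64% of that charge as chains begun, so the monomer in chains, 94.8% of the free monomer charged, averages 1360 units.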